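**Your question.** Per hour, the east run's target fell by a nearly steady fraction late on, from 18.0 % at 15.0 h to 11.2 % at 25.0 h. That reads as 0.0474 /h. Call it the tail rate, the pseudo-first-order fraction of target lost per hour past the peak; multiplied by the hours elapsed, it counts loss turnovers.

all flasks: gas phase 51 mM (held)

| charge | substrate | remark | time |
|---|---|---|---|
| north | 0.082 M (fed, over 8.0 min) | the very flask that is asked about, followed so far |  |
| east | 0.055 M (fed, over 8.0 min) | run made earlier |  |
| flask | 0.082 M (fed, over 8.0 min) |  | 25 h |

| north: time / h | north: target / % | east: time / h | east: target / % |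
|---|---|---|---|
| 1.33 | 16.6 | 1.33 | 16.6 |
| 2.00 | 20.6 | 2.50 | 22.9 |
| 3.00 | 24.3 | 4.00 | 26.4 |
| 4.00 | 25.5 | 8.00 | 24.5 |
| 6.00 | 26.7 | 15.0 | 18.0 |
| 10.0 | 23.1 | 25.0 | 11.2 |

(readings scatter by 0.5 percentage points)

- the best time, 25 h at the latest, for target
- the amount of target, in percent of the substrate charged, at that time
- the first time at which target reaches 18 %, in the same percent

- at the start none of the gas phase is in solution

**Your hunch.** You expect a long stir to cost little, but the count says otherwise. North and east read alike early, 16.6 % against 16.6 % at 1.33 h, so I carry the tail rate over to north. From 10.0 h to 25 h that makes 0.711 turnovers, which leaves about 11.3 %, less than the 26.7 % read at 6.00 h. Stop near that reading, my own choice of time. A straight line between the readings on either side gives 1.56 h for the first crossing.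

**The forecast.** It says 26.7 % (26.1 % to 27.4 %) at 5.3 h (4.5 h to 6.3 h), earlier than my stop, and a first crossing at 1.55 h (1.47 h to 1.64 h). Its ground for taking the formation as roughly first order: “the formation percentage barely depends on substrate concentration”.

**The flask.** It gives 26.1 % at 5.03 h and crosses at 1.60 h, all within tolerance, with the amount at the forecast's low end.

    gas phase ⇌ dissolved gas, rate k1*(csat - [dissolved gas]) (kL = 0.0174 /min)
    substrate + dissolved gas ⇌ target (K = 10.0 /M, k = 0.525 /M/min)
    dissolved gas + target → over-reacted product (k = 0.0492 /M/min)
    dissolved gas ⇌ dormant form (K = 0.790, k = 0.0456 /min)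

At 25.0 h the flask's substrate has a half-life into target, by the forward rate alone, of 0.45 h, far shorter than the 14.6 h that the tail rate read on the east run gives target. At that time the flask holds 25.9 % substrate beside 12.2 % target, against the 11.3 % of target counted. A neighbour flask with the same amounts, read at 96.0 h, counts to 0.390 % of target and holds 0.399 %.

Readings and results were computed for substances that don't exist; noise was put on by code.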